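The readings are calculated for an exercise.

X grows as E meets D, so my quick number for you is a count of lifetimes of D.

all flasks: G 0.020 M
- larch: L 0.90 equiv; Z 1 equiv; run made earlier
- oak: L 0.45 equiv; Z 1 equiv; run made earlier
- teal: L 0.900 equiv (fed, over 15 h); Z 1.00 equiv; all else is in the flask from the start; the feed brings no volume worth counting; time 3.0 d
- violet: L 0.900 equiv; Z 1.00 equiv (fed, over 15 h); all else is in the flask from the start; the feed brings no volume worth counting; time 3.0 d
- blue: L 0.900 equiv; Z 1.00 equiv; everything together at the start; time 3.0 d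

| run | time / h | X / % | D / % |
|---|---|---|---|
| larch | 2.50 | 5.7 | 32.0 |
| larch | 6.00 | 17.5 | 27.7 |
| larch | 12.0 | 30.6 | 21.7 |
| larch | 20.0 | 43.4 | 15.8 |
| larch | 25.0 | 48.4 | 12.4 |
| larch | 30.0 | 52.9 | 10.2 |
| larch | 40.0 | 58.4 | 7.0 |
| oak | 1.00 | 0.8 | 11.3 |
| oak | 2.00 | 3.5 | 14.6 |
| oak | 2.50 | 3.3 | 14.3 |
| oak | 4.00 | 7.3 | 12.9 |
| oak | 6.00 | 10.1 | 11.5 |
| oak | 10.0 | 15.2 | 8.4 |
| oak | 15.0 | 21.2 | 6.4 |

(scatter of a reading: 0.5 percentage points)

- percent here means G units held: one X counts as two
- G is a solid; its amount is given per volume of the solution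
- candidate steps: E + D -> X; G <-> E; L + Z -> J; E + L -> D; Z <-> Q
- at the start none of G is in solution

- the flask that comes out highest in amount of X, in percent of the G charged, or "all alike" when all lie within 1.5 percentage points (teal / violet / blue / all alike)
- X at the end, in percent of the G charged, teal
- X at the end, in percent of the G charged, violet
- X at the end, in percent of the G charged, blue

In larch, D falls from 21.7% at 12.0 h to 10.2% at 30.0 h, a rate of 0.0419 /h. I take the G units in neither D nor X as E, and they average 8.46 mM over that stretch. Dividing gives 4.96 /M/h, a reading I call the link-loss constant κ: the pseudo-first-order rate of loss of D per molar of E. The lifetime of D is the reciprocal of κ[E], where [E] is the concentration of E.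

Blue has the charge of larch. By 40.0 h, larch holds 36.2% of G as links, counted as D plus half of X. So E in blue heads for 27.6%, and D lives about 36.5 h. Running on from the last 7.0% of D in larch, I get X 66.6% for blue.

For teal I guess that half of the L reaches links, which is 45.0% of G. Counted from mid-feed, the ratio of D to E in teal falls to 0.432, so D in teal is 7.59% and X is 74.8%. For violet I have no reckoning of my own and keep your forecast.

Your forecast says blue, with teal 68.6%, violet 44% and blue 69.7%, adding “Blue and teal are close”. I differ on two flasks: my blue stands below yours and my teal above yours. I put the X of teal higher than that of blue, so I commit to teal.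

The flasks give teal 75.2%, violet 47.1% and blue 67.6%, so teal is highest.

    E + D → X (k = 0.0770 /M/min)
    G ⇌ E, rate k2*(cs2 - [E]) while solid is left; crystals form when [E] > cs2 (solubility = 18.0 mM, k = 0.0410 /min)
    L + Z → J (k = 1.10 /M/min)
    E + L → D (k = 1.10 /M/min)
    Z ⇌ Q (K = 3.00, k = 7.60 × 10⁻⁴ /min)

In violet, E stands at 0.511% at 3.00 d, which makes the lifetime of D 82.3 d, far longer than the run, and X reaches just 48.2% at 30.0 d. The neighbour of violet with 1.70 equiv of Z holds E 0.932% at 3.00 d, so its D has a lifetime of 45.1 d, again far longer than the run, and that flask stands at D 44.9% and X 54.1%.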